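(All constants were chosen freely; the rest is arithmetic.)

Compare these flasks by the product they hold at the end.

    starting material → intermediate A (k1 = 0.012 s⁻¹, Ea1 = 99.0 kJ mol⁻¹)
    intermediate A → intermediate B (k2 = 1.9 × 10⁻⁴ s⁻¹, Ea2 = 98.0 kJ mol⁻¹)
    intermediate B → intermediate C (k3 = 8.0 × 10⁻⁴ s⁻¹, Ea3 = 103 kJ mol⁻¹)
    intermediate C → product (k4 = 0.0052 s⁻¹, Ea4 = 90.0 kJ mol⁻¹)
    starting material + protic impurity → quenched substrate (k5 = 0.36 M⁻¹ s⁻¹, Ea5 = 52.0 kJ mol⁻¹)
    (constants at 50 °C)

| setting | south-west | west | south | north-west |
|---|---|---|---|---|
| starting material | 0.22 M | 0.22 M | 0.22 M | 0.22 M |
| protic impurity | 0.0220 M | 0.0220 M | 0.0220 M | 0.0220 M |
| temperature | −10 °C |  | 20 °C | 50 °C |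
| time | 40 min | 40 min | 40 min | 40 min |
| remark |  | at −10 °C until 8.0 min, from then on at 50 °C |  |  |

- at 50 °C the constants are as listed, elsewhere as the activation energies make them

* the best flask by amount of product, in percent of the starting material charged; "all alike" if 1.5 percentage points covers them all (south-west / west / south / north-west / all alike)
* amount of product at the end, in percent of the starting material charged, south-west
* amount of product at the end, in percent of the starting material charged, west
* amount of product at the end, in percent of the starting material charged, south
* amount of product at the end, in percent of the starting material charged, north-west

- The ladder starts in north-west, where the constants stand as listed. In north-west the protic impurity has the shortest life, 0.210 min against the charged starting material, so it should turn 10.0% of the charge into quenched substrate and leave 90.0% for the chain.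
- On the next rung of north-west, starting material passes into intermediate A with a life of 1.39 min.
- Further up in north-west, intermediate C lives 3.21 min and intermediate B lives 20.8 min, so both are shorter-lived than the run and hold material in transit.
- The top rung in north-west is the life of intermediate A, the reciprocal of the constant of its step to intermediate B: 87.7 min. At that temperature, the fraction of intermediate A left after a time is e raised to minus that time over this life.
- This life is the longest on the ladder and longer than the run, so in north-west the step from intermediate A is the rate-limiting step and intermediate A is the resting state.
- The hand reckoning for north-west lets the decay begin one starting-material life late, which leaves a fraction 0.644. Intermediate A should then stand at 58.0% of the charge, and 32.0% should be shared among intermediate B, intermediate C and product.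
- West spends 8.0 min cold, where the life of intermediate A is 5980 h, so its clock starts at the change. The reckoning for west gives 26.5% shared the same way, less than in north-west.
- South has a life of 61.1 h, so under 1.09% of its intermediate A moves on. South-west, with a longer life, should show about zero product too, and the reckoning therefore puts north-west first.
- The forecast names north-west as best, with 0% in south-west, 11.2% in west, <0.001% in south and 16.3% in north-west, and holds that “the cold flasks, lagging through a four-step chain, show effectively nothing”.
- The simulation gives north-west as best, with product 0% in south-west, 11.2% in west, 0% in south and 16.3% in north-west. North-west holds 58.0% intermediate A, and its intermediate B, intermediate C and product add up to 32.1%, against the reckoned 32.0%.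
- North-west has not come to rest at 40.0 min: its intermediate A stands at 58.0%, more than its product, intermediate B or intermediate C. At 400 min the life predicts 0.956% intermediate A; north-west shows 0.957%, with product risen to 88.7%. For west at 400 min the same life, counted from the change, predicts 1.05%; west shows 1.05%, with product at 88.6%. South-west at 400 min still holds 84.3% starting material, and its product stays at 0%.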